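**Plan**

- Retrosynthetic cuts: (a) the CH2–C(sp2) bond between the methylene α to the side-chain ketone and the methyl-bearing carbon of the Z-alkene; (b) the ketone C–CH2Cl bond and the carbinol–vinyl bond of the enone arm, both made on a temporary δ-lactone; (c) the C=C bond of a Z-iodoalkene; (d) the C2–C3 bond of ring A of a meso cis-bicyclo[3.3.0]octan-3-one.
- Forward order: the bicyclic ketone comes from the commercial dione, ring A is opened to the cis-1,2-dimethylcyclopentane with two different arms, the enone arm and the chloromethyl ketone are installed, and the aryl-alkenyl iodide is joined last; only desilylation follows.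
- Stereochemistry: the cis relation of the two quaternary carbons comes from the ring fusion, and the absolute configuration from an enantioselective deprotonation of the meso ketone. The E-enone comes from syn-hydrostannation, and the Z-alkene from a cis-selective Wittig reaction whose geometry is retained in the coupling.
- Enabling feature: the joining CH2 sits between the ketone C=O and the alkene carbon (a β,γ-unsaturated ketone), so one partner can be an α-chloro ketone with an activated C–Cl bond and the other a configurationally fixed alkenyl iodide. The cyclopentane with its cis CH2C(=O) and C(=O) arms is ring B of a bicyclo[3.3.0]octane whose ring A is cleaved.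

Key step: step 13

Remark: the (R,R)-amide of step 3 is assumed to remove the enantiotopic proton that leads to the drawn silyl enol ether; if the sense proves opposite, the (S,S)-amide is used and nothing else changes.

**Route**

Step 1
Reactants: 1 cis-1,5-dimethylbicyclo[3.3.0]octane-3,7-dione
Product: 2 cis-1,5-dimethylbicyclo[3.3.0]octane-3,7-dione mono(ethylene ketal)
Conditions: ethylene glycol (1 equiv), p-TsOH (cat.), benzene, reflux, Dean–Stark
Reagents that add atoms: ethylene glycol, OCCO
Why: Acid-catalysed ketalisation with azeotropic removal of water should give the monoketal as the main part of a statistical mixture, from which dione and bisketal are recycled; no stereocentre is affected.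

Step 2
Reactants: 2 cis-1,5-dimethylbicyclo[3.3.0]octane-3,7-dione mono(ethylene ketal)
Product: 5 cis-1,5-dimethylbicyclo[3.3.0]octan-3-one (meso), via hydrazone 3 (not isolated), via dioxolane 4 (not isolated)
Conditions: N2H4·H2O, KOH, diethylene glycol, 130 then 200 °C; then 2 M HCl, THF, rt
Reagents that add atoms: water, O
Why: Wolff–Kishner reduction removes the free ketone while the base-stable ketal survives, and aqueous acid in the work-up then hydrolyses the ketal to the meso ketone.

Step 3
Reactants: 5 cis-1,5-dimethylbicyclo[3.3.0]octan-3-one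
Product: 6 (1R,5S)-1,5-dimethyl-3-(trimethylsilyloxy)bicyclo[3.3.0]oct-2-ene
Conditions: (R,R)-bis(1-phenylethyl)amine, n-BuLi, LiCl, THF, −78 °C; TMSCl, then 5, −100 °C
Reagents that add atoms: chlorotrimethylsilane, C[Si](C)(C)Cl
Why: Enantioselective deprotonation of a meso ketone by a C2-symmetric chiral lithium amide with in situ silyl trapping should distinguish the two enantiotopic α-methylene groups, which places the enol double bond towards C2 and fixes both quaternary centres as (1R,5S); their cis relation is inherited from the ring fusion.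

Step 4
Reactants: 6 (1R,5S)-1,5-dimethyl-3-(trimethylsilyloxy)bicyclo[3.3.0]oct-2-ene
Product: 8 methyl 2-[(1S,2S)-2-formyl-1,2-dimethylcyclopentyl]acetate, via aldehyde acid 7 (not isolated)
Conditions: O3, CH2Cl2/MeOH, −78 °C; Me2S, −78 °C to rt; then K2CO3, MeI, DMF, rt
Reagents that add atoms: ozone, [O-][O+]=O; iodomethane, CI
Why: Ozonolysis of the silyl enol ether cleaves C2–C3 to an aldehyde on the quaternary carbon and a carboxylic acid on the CH2 arm, and O-alkylation of the open carboxylate gives the normal methyl ester; neither quaternary centre can epimerise.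

Step 5
Reactants: 9 2-methylbut-3-yn-2-ol
Product: 11 (E)-4-iodo-2-methylbut-3-en-2-ol, via alkenylstannane 10 (not isolated)
Conditions: Bu3SnH, PdCl2(PPh3)2 (divalent palladium, 2 mol %), THF, 0 °C to rt; then I2, CH2Cl2, 0 °C
Reagents that add atoms: iodine, II
Why: Palladium-catalysed syn-hydrostannation of the terminal alkyne places tin on the terminal carbon trans to the bulky carbinol group, and iododestannylation proceeds with retention to the E-alkenyl iodide.

Step 6
Reactants: 8 methyl 2-[(1S,2S)-2-formyl-1,2-dimethylcyclopentyl]acetate; 11 (E)-4-iodo-2-methylbut-3-en-2-ol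
Product: 13 cis-fused δ-lactone (4aS,7aS)-1-[(E)-3-hydroxy-3-methylbut-1-enyl]-4a,7a-dimethylhexahydrocyclopenta[c]pyran-3(1H)-one (both C1 epimers), via hydroxy ester 12 (not isolated)
Conditions: CrCl2 (divalent chromium, 5 equiv), NiCl2 (divalent nickel, 2 mol %), DMSO, rt; aqueous work-up; PPTS (cat.), toluene, 60 °C
Reagents that add atoms: none
Why: In this Nozaki–Hiyama–Kishi reaction the alkenylchromium reagent (E geometry retained) should add to the hindered aldehyde in the presence of the ester and the free tertiary alcohol, and the new alcohol lactonises onto the cis ester arm; the new carbinol centre is uncontrolled and is removed by oxidation in step 8.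

Step 7
Reactants: 13 cis-fused δ-lactone
Product: 14 (4aS,7aS)-3-(chloromethyl)-1-[(E)-3-hydroxy-3-methylbut-1-enyl]-4a,7a-dimethyloctahydrocyclopenta[c]pyran-3-ol (lactol form of the δ-hydroxy chloromethyl ketone)
Conditions: ICH2Cl (3 equiv), MeLi·LiBr (4 equiv, added dropwise), THF/Et2O, −78 °C; AcOH, −78 °C
Reagents that add atoms: chloroiodomethane, ClCI
Why: Chloromethyllithium made by iodine–lithium exchange in the presence of the lactone adds once to the lactone carbonyl, because the tetrahedral lithium hemiketal alkoxide does not collapse at −78 °C (carbenoid homologation of an ester to a chloromethyl ketone); the first equivalent of MeLi is consumed by the tertiary alcohol.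

Step 8
Reactants: 14 chloromethyl lactol
Product: 15 (E)-1-[(1S,2S)-2-(3-chloro-2-oxopropyl)-1,2-dimethylcyclopentyl]-4-hydroxy-4-methylpent-2-en-1-one
Conditions: Dess–Martin periodinane, CH2Cl2 (water-saturated), rt
Reagents that add atoms: none
Why: Dess–Martin oxidation should act on the open δ-hydroxy ketone tautomer of the lactol, turning the secondary allylic alcohol into the enone and so freeing the chloromethyl ketone; the tertiary alcohol cannot be oxidised.

Step 9
Reactants: 16 2-allyl-6-methylphenol
Product: 17 2-allyl-6-methyl-1,4-benzoquinone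
Conditions: Co(salen) [Co(C16H14N2O2), divalent cobalt] (5 mol %), O2 (1 atm), DMF, rt
Reagents that add atoms: dioxygen, O=O
Why: Cobalt–salen catalysed aerobic oxidation of a 2,6-disubstituted phenol should give the para-quinone, because both ortho positions are blocked and the para position is free.

Step 10
Reactants: 17 2-allyl-6-methyl-1,4-benzoquinone
Product: 19 1-allyl-2,5-bis(tert-butyldimethylsilyloxy)-3-methylbenzene, via hydroquinone 18 (not isolated)
Conditions: Na2S2O4, Et2O/H2O, rt; organic layer dried and concentrated under argon; then TBSCl, imidazole, DMAP (cat.), DMF, 40 °C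
Reagents that add atoms: tert-butyldimethylsilyl chloride, CC(C)(C)[Si](C)(C)Cl
Why: Dithionite reduces the quinone to the hydroquinone, which is silylated at both oxygens (silyl ether formation) before it can reoxidise in air.

Step 11
Reactants: 19 1-allyl-2,5-bis(tert-butyldimethylsilyloxy)-3-methylbenzene
Product: 20 2-[2,5-bis(tert-butyldimethylsilyloxy)-3-methylphenyl]acetaldehyde
Conditions: OsO4 (2 mol %), NaIO4, 2,6-lutidine, dioxane/H2O (3:1), rt
Reagents that add atoms: osmium tetroxide (catalytic oxygen carrier), O=[Os](=O)(=O)=O; sodium periodate, [Na+].[O-]I(=O)(=O)=O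
Why: Lemieux–Johnson cleavage (catalytic dihydroxylation, then periodate glycol cleavage) acts only on the monosubstituted alkene and should give the arylacetaldehyde under buffered conditions.

Step 12
Reactants: 20 2-[2,5-bis(tert-butyldimethylsilyloxy)-3-methylphenyl]acetaldehyde
Product: 21 (Z)-1-[2,5-bis(tert-butyldimethylsilyloxy)-3-methylphenyl]-3-iodobut-2-ene
Conditions: EtPPh3I, n-BuLi, THF, rt; I2, −78 °C; NaN(SiMe3)2, −20 °C; then 20, −78 to −20 °C
Reagents that add atoms: ethyltriphenylphosphonium iodide, CC[P+](c1ccccc1)(c1ccccc1)c1ccccc1.[I-]; iodine, II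
Why: The Stork–Zhao-type Wittig reaction of the non-stabilised α-iodo ylide Ph3P=C(I)CH3 at low temperature is cis-selective, which should place iodine and the CH2Ar group on the same side (Z).

Step 13
Reactants: 15 (E)-1-[(1S,2S)-2-(3-chloro-2-oxopropyl)-1,2-dimethylcyclopentyl]-4-hydroxy-4-methylpent-2-en-1-one; 21 (Z)-1-[2,5-bis(tert-butyldimethylsilyloxy)-3-methylphenyl]-3-iodobut-2-ene
Product: 22 (2E)-1-[(1S,2S)-2-[(4Z)-6-[2,5-bis(tert-butyldimethylsilyloxy)-3-methylphenyl]-4-methyl-2-oxohex-4-enyl]-1,2-dimethylcyclopentyl]-4-hydroxy-4-methylpent-2-en-1-one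
Conditions: NiBr2(bpy) (divalent nickel, 10 mol %), Bu4NBr, DMF, undivided cell, aluminium rod anode, nickel-foam cathode, constant current, 60 °C, 15 added by syringe pump
Reagents that add atoms: none
Why: Zerovalent nickel formed at the cathode from NiBr2(bpy) inserts into the C–I bond of 21 with retention of the Z geometry, the alkenylnickel is reduced by one electron and then takes up the activated C–Cl bond of the chloromethyl ketone 15, and reductive elimination from the resulting alkenyl(2-oxoalkyl)nickel forms the CH2–C(sp2) bond while aluminium ions from the anode bind the two halides. The closest known reaction type is the nickel-catalysed electroreductive cross-coupling of α-chloro ketones and α-chloro esters with aryl and alkenyl halides at a sacrificial anode (a cross-electrophile coupling). No ring is closed and no stereocentre is formed, and the two quaternary centres lie three and four bonds away from the reacting carbon and are not touched. The step needs cross-coupling instead of hydrodechlorination or dimerisation, retention of the alkene geometry, and a double bond that stays out of conjugation with the new ketone. Slow addition of 15 to the alkenylnickel formed first secures the first point, stereoretentive oxidative addition at an alkenyl iodide the second, and the base-free neutral medium the third, since the doubly activated CH2 is never deprotonated. The enone of 15 is not reduced at the potential of the nickel couple and is shielded by the quaternary carbon on one side and the fully substituted carbinol carbon on the other.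

Step 14
Reactants: 22 bis(silyl ether) of the target
Product: 23 (2E)-1-[(1S,2S)-2-[(4Z)-6-(2,5-dihydroxy-3-methylphenyl)-4-methyl-2-oxohex-4-enyl]-1,2-dimethylcyclopentyl]-4-hydroxy-4-methylpent-2-en-1-one (target)
Conditions: HF·pyridine, pyridine, THF, 0 °C to rt, argon
Reagents that add atoms: none
Why: Fluoride cleaves the two aryl silyl ethers (Si–F bond formation) under buffered conditions that should neither enolise the β,γ-unsaturated ketone nor ionise the tertiary allylic alcohol.

**Compound list**

1 | cis-1,5-dimethylbicyclo[3.3.0]octane-3,7-dione (meso, methyl groups on the same face) | C[C@@]12CC(=O)C[C@]1(C)CC(=O)C2 | starting material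
2 | cis-1,5-dimethylbicyclo[3.3.0]octane-3,7-dione mono(ethylene ketal) | C[C@@]12CC(=O)C[C@]1(C)CC3(OCCO3)C2 | intermediate
3 | hydrazone of 2 at the free ketone | C[C@@]12CC(=NN)C[C@]1(C)CC3(OCCO3)C2 | intermediate
4 | 3,3-(ethylenedioxy)-cis-1,5-dimethylbicyclo[3.3.0]octane | C[C@@]12CCC[C@]1(C)CC3(OCCO3)C2 | intermediate
5 | cis-1,5-dimethylbicyclo[3.3.0]octan-3-one (meso) | C[C@@]12CC(=O)C[C@]1(C)CCC2 | intermediate
6 | (1R,5S)-1,5-dimethyl-3-(trimethylsilyloxy)bicyclo[3.3.0]oct-2-ene | C[C@@]12C=C(O[Si](C)(C)C)C[C@]1(C)CCC2 | intermediate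
7 | 2-[(1S,2S)-2-formyl-1,2-dimethylcyclopentyl]acetic acid | OC(=O)C[C@]1(C)CCC[C@]1(C)C=O | intermediate
8 | methyl 2-[(1S,2S)-2-formyl-1,2-dimethylcyclopentyl]acetate | COC(=O)C[C@]1(C)CCC[C@]1(C)C=O | intermediate
9 | 2-methylbut-3-yn-2-ol | CC(C)(O)C#C | starting material
10 | (E)-2-methyl-4-(tributylstannyl)but-3-en-2-ol | CCCC[Sn](CCCC)(CCCC)/C=C/C(C)(C)O | intermediate
11 | (E)-4-iodo-2-methylbut-3-en-2-ol | CC(C)(O)/C=C/I | intermediate
12 | methyl 2-[(1S,2S)-2-[(E)-1,4-dihydroxy-4-methylpent-2-enyl]-1,2-dimethylcyclopentyl]acetate (both carbinol epimers) | COC(=O)C[C@]1(C)CCC[C@]1(C)C(O)/C=C/C(C)(C)O | intermediate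
13 | (4aS,7aS)-1-[(E)-3-hydroxy-3-methylbut-1-enyl]-4a,7a-dimethylhexahydrocyclopenta[c]pyran-3(1H)-one (cis-fused δ-lactone, both C1 epimers) | O=C1C[C@]2(C)CCC[C@]2(C)C(O1)/C=C/C(C)(C)O | intermediate
14 | (4aS,7aS)-3-(chloromethyl)-1-[(E)-3-hydroxy-3-methylbut-1-enyl]-4a,7a-dimethyloctahydrocyclopenta[c]pyran-3-ol (lactol, epimers at C1 and C3) | OC1(CCl)C[C@]2(C)CCC[C@]2(C)C(O1)/C=C/C(C)(C)O | intermediate
15 | (E)-1-[(1S,2S)-2-(3-chloro-2-oxopropyl)-1,2-dimethylcyclopentyl]-4-hydroxy-4-methylpent-2-en-1-one | ClCC(=O)C[C@]1(C)CCC[C@]1(C)C(=O)/C=C/C(C)(C)O | intermediate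
16 | 2-allyl-6-methylphenol | C=CCc1cccc(C)c1O | starting material
17 | 2-allyl-6-methyl-1,4-benzoquinone | C=CCC1=CC(=O)C=C(C)C1=O | intermediate
18 | 2-allyl-6-methylbenzene-1,4-diol | C=CCc1cc(O)cc(C)c1O | intermediate
19 | 1-allyl-2,5-bis(tert-butyldimethylsilyloxy)-3-methylbenzene | C=CCc1cc(O[Si](C)(C)C(C)(C)C)cc(C)c1O[Si](C)(C)C(C)(C)C | intermediate
20 | 2-[2,5-bis(tert-butyldimethylsilyloxy)-3-methylphenyl]acetaldehyde | O=CCc1cc(O[Si](C)(C)C(C)(C)C)cc(C)c1O[Si](C)(C)C(C)(C)C | intermediate
21 | (Z)-1-[2,5-bis(tert-butyldimethylsilyloxy)-3-methylphenyl]-3-iodobut-2-ene | C/C(I)=C/Cc1cc(O[Si](C)(C)C(C)(C)C)cc(C)c1O[Si](C)(C)C(C)(C)C | intermediate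
22 | (2E)-1-[(1S,2S)-2-[(4Z)-6-[2,5-bis(tert-butyldimethylsilyloxy)-3-methylphenyl]-4-methyl-2-oxohex-4-enyl]-1,2-dimethylcyclopentyl]-4-hydroxy-4-methylpent-2-en-1-one | C/C(=C/Cc1cc(O[Si](C)(C)C(C)(C)C)cc(C)c1O[Si](C)(C)C(C)(C)C)CC(=O)C[C@]1(C)CCC[C@]1(C)C(=O)/C=C/C(C)(C)O | intermediate
23 | (2E)-1-[(1S,2S)-2-[(4Z)-6-(2,5-dihydroxy-3-methylphenyl)-4-methyl-2-oxohex-4-enyl]-1,2-dimethylcyclopentyl]-4-hydroxy-4-methylpent-2-en-1-one | C/C(=C/Cc1cc(O)cc(C)c1O)CC(=O)C[C@]1(C)CCC[C@]1(C)C(=O)/C=C/C(C)(C)O | target

**Step count**

Total step count: 14.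
Longest linear sequence: 9 steps (steps 1, 2, 3, 4, 6, 7, 8, 13, 14).

**Steps most likely to fail**

Step 13. The chloromethyl ketone may be consumed by hydrodechlorination, or its transient metal enolate may close onto the enone carbonyl in a six-membered aldol-type cyclisation, faster than it is captured by the alkenylnickel. The fallback sets out from lactone 13 and returns at 22, and joins a preformed enolate equivalent to an alkenylpalladium species instead of coupling two electrophiles. Lactone 13 is opened with MeLi (THF, −78 °C) to the methyl lactol (4aS,7aS)-1-[(E)-3-hydroxy-3-methylbut-1-enyl]-3,4a,7a-trimethyloctahydrocyclopenta[c]pyran-3-ol F1. Dess–Martin oxidation gives the diketone (E)-1-[(1S,2S)-1,2-dimethyl-2-(2-oxopropyl)cyclopentyl]-4-hydroxy-4-methylpent-2-en-1-one F2. LiN(i-Pr)2 with TMSCl present (THF, −78 °C) silylates the methyl-side enolate and the tertiary alcohol to give the bis-silyl enol ether (E)-1-[(1S,2S)-1,2-dimethyl-2-[2-(trimethylsilyloxy)prop-2-enyl]cyclopentyl]-4-methyl-4-(trimethylsilyloxy)pent-2-en-1-one F3. The tin enolate formed from F3 and Bu3SnF is coupled with iodide 21 under PdCl2[P(o-tol)3]2 (divalent palladium, toluene, 90 °C; Stille-type α-alkenylation of a tin enolate) to the tertiary O-trimethylsilyl ether of 22 F4. F4 loses its silyl group on work-up with dilute citric acid and so gives 22.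

Step 3. The base may discriminate poorly between the two enantiotopic α-methylene groups, or the enolate may equilibrate before it is trapped, so that the enol ether is formed with low enantiomeric purity. The fallback sets out from ketone 5 and returns at aldehyde ester 8, and moves the desymmetrisation to an oxygen-insertion step. Ketone 5 is oxidised in an enantioselective Baeyer–Villiger reaction by a cyclohexanone-monooxygenase-type enzyme (whole cells, O2, glucose; enzyme chosen from a panel for the required sense) to the lactone (4aS,7aS)-4a,7a-dimethylhexahydrocyclopenta[c]pyran-3(1H)-one F5. Saponification (LiOH, THF/H2O) gives lithium 2-[(1S,2S)-2-(hydroxymethyl)-1,2-dimethylcyclopentyl]acetate F6. Alkylation of this carboxylate with MeI in DMF gives methyl 2-[(1S,2S)-2-(hydroxymethyl)-1,2-dimethylcyclopentyl]acetate F7, and Dess–Martin oxidation of F7 gives 8.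

Step 12. The basic ylide may enolise the arylacetaldehyde, and the cis selectivity of the olefination may erode, which would lower both conversion and the geometric purity of the iodoalkene. The fallback sets out from aldehyde 20 and returns at 22, and takes the geometry from a stereoselective mono-coupling instead of a Wittig reaction. Corey–Fuchs dibromo-olefination (CBr4, PPh3, CH2Cl2, 0 °C) gives 1-[2,5-bis(tert-butyldimethylsilyloxy)-3-methylphenyl]-3,3-dibromoprop-2-ene F8. A Negishi coupling with MeZnCl under PdCl2[O(C6H4PPh2)2] (divalent palladium, THF, 0 °C) replaces only the bromine trans to the CH2Ar group and gives (Z)-1-[2,5-bis(tert-butyldimethylsilyloxy)-3-methylphenyl]-3-bromobut-2-ene F9. F9 is used in place of 21 under the conditions of step 13 and gives 22.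

Further compounds
F1 | step 13 | (4aS,7aS)-1-[(E)-3-hydroxy-3-methylbut-1-enyl]-3,4a,7a-trimethyloctahydrocyclopenta[c]pyran-3-ol | CC1(O)C[C@]2(C)CCC[C@]2(C)C(O1)/C=C/C(C)(C)O
F2 | step 13 | (E)-1-[(1S,2S)-1,2-dimethyl-2-(2-oxopropyl)cyclopentyl]-4-hydroxy-4-methylpent-2-en-1-one | CC(=O)C[C@]1(C)CCC[C@]1(C)C(=O)/C=C/C(C)(C)O
F3 | step 13 | (E)-1-[(1S,2S)-1,2-dimethyl-2-[2-(trimethylsilyloxy)prop-2-enyl]cyclopentyl]-4-methyl-4-(trimethylsilyloxy)pent-2-en-1-one | C=C(O[Si](C)(C)C)C[C@]1(C)CCC[C@]1(C)C(=O)/C=C/C(C)(C)O[Si](C)(C)C
F4 | step 13 | tertiary O-trimethylsilyl ether of 22 | C/C(=C/Cc1cc(O[Si](C)(C)C(C)(C)C)cc(C)c1O[Si](C)(C)C(C)(C)C)CC(=O)C[C@]1(C)CCC[C@]1(C)C(=O)/C=C/C(C)(C)O[Si](C)(C)C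
F5 | step 3 | (4aS,7aS)-4a,7a-dimethylhexahydrocyclopenta[c]pyran-3(1H)-one | O=C1C[C@]2(C)CCC[C@]2(C)CO1
F6 | step 3 | lithium 2-[(1S,2S)-2-(hydroxymethyl)-1,2-dimethylcyclopentyl]acetate | [Li+].[O-]C(=O)C[C@]1(C)CCC[C@]1(C)CO
F7 | step 3 | methyl 2-[(1S,2S)-2-(hydroxymethyl)-1,2-dimethylcyclopentyl]acetate | COC(=O)C[C@]1(C)CCC[C@]1(C)CO
F8 | step 12 | 1-[2,5-bis(tert-butyldimethylsilyloxy)-3-methylphenyl]-3,3-dibromoprop-2-ene | BrC(Br)=CCc1cc(O[Si](C)(C)C(C)(C)C)cc(C)c1O[Si](C)(C)C(C)(C)C
F9 | step 12 | (Z)-1-[2,5-bis(tert-butyldimethylsilyloxy)-3-methylphenyl]-3-bromobut-2-ene | C/C(Br)=C/Cc1cc(O[Si](C)(C)C(C)(C)C)cc(C)c1O[Si](C)(C)C(C)(C)C
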